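**Retrosynthetic overview**

1. Target 21 ⇐ BBr3 O-demethylation of macrocyclic phenol 20 ⇐ dehydrogenation (aromatization) of ring A in macrocyclic enone 17.
2. 17 ⇐ closure of the 20-membered ring: the ring B phenoxide oxygen displaces chloride from C3 of a 3-chlorocyclohex-2-enone (15), so the diaryl ether C–O bond is made while ring A is still a partly saturated ring.
3. Enabling feature: in ring A the C–OAr carbon, the C–OH carbon and the chain-bearing carbon are mutually meta (a 5-alkylresorcinol). This is the C1/C3/C5 pattern of a 5-alkylcyclohexane-1,3-dione whose two carbonyl carbons are equivalent, so either may become C–OAr and the other C–OH. On ring B the ether oxygen lies between two oxygenated ortho carbons with the chain para, so its phenoxide can react only at oxygen.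
4. 15 ⇐ dione 14 ⇐ Michael/Claisen annulation of diethyl malonate onto enone 8; the tether comes from 12-bromododecan-1-ol and 4-(benzyloxy)-3,5-dimethoxybenzaldehyde by two Wittig reactions.
5. Ring order: ring B is bought; ring A is built as a cyclohexane-1,3-dione (step 5); the macrocycle is closed (step 8); ring A is aromatized (step 9).

Key step: step 8

Remark on the chemistry: the target has no stereocentre. The alkene made in step 2 is carried as a Z/E mixture and the ring stereocentre of 10–12 and 15–18 as a racemate, because the alkene is erased in step 6 and the stereocentre in step 9.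

**Step 1**
Reactants: 1 12-bromododecan-1-ol; 2 triphenylphosphine
Product: 3 (12-hydroxydodecyl)triphenylphosphonium bromide
Conditions: PPh3, MeCN, reflux
Reagents that add atoms: none
Why: SN2 quaternization of the phosphine by the primary bromide (phosphonium salt formation), which the free hydroxyl does not disturb.

**Step 2**
Reactants: 3 (12-hydroxydodecyl)triphenylphosphonium bromide; 4 4-(benzyloxy)-3,5-dimethoxybenzaldehyde
Product: 5 13-[4-(benzyloxy)-3,5-dimethoxyphenyl]tridec-12-en-1-ol (Z/E mixture)
Conditions: NaHMDS (2.1 equiv), THF, 0 °C; then 4, −78 °C → rt; aqueous quench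
Reagents that add atoms: none
Why: Wittig olefination of the non-stabilised ylide (formed together with the alkoxide by two equivalents of base) joins ring B to the chain; the alkene should be mainly Z, and its geometry is irrelevant because it is hydrogenated in step 6.

**Step 3**
Reactants: 5 13-[4-(benzyloxy)-3,5-dimethoxyphenyl]tridec-12-en-1-ol
Product: 6 13-[4-(benzyloxy)-3,5-dimethoxyphenyl]tridec-12-enal (Z/E mixture)
Conditions: Dess–Martin periodinane (1.2 equiv), CH2Cl2, 0 °C → rt
Reagents that add atoms: none
Why: Dess–Martin oxidation should take the primary alcohol to the aldehyde without touching the alkene, the benzyl ether or the fully etherified arene.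

**Step 4**
Reactants: 6 13-[4-(benzyloxy)-3,5-dimethoxyphenyl]tridec-12-enal; 7 1-(triphenyl-λ5-phosphanylidene)propan-2-one
Product: 8 (3E)-16-[4-(benzyloxy)-3,5-dimethoxyphenyl]hexadeca-3,15-dien-2-one (15-alkene Z/E mixture)
Conditions: toluene, 90 °C
Reagents that add atoms: none
Why: Wittig olefination with the stabilised acetonylidene ylide should give the (E)-enone needed as Michael acceptor.

**Step 5**
Reactants: 8 (3E)-16-[4-(benzyloxy)-3,5-dimethoxyphenyl]hexadeca-3,15-dien-2-one; 9 diethyl malonate
Product: 13 5-{12-[4-(benzyloxy)-3,5-dimethoxyphenyl]dodec-11-en-1-yl}cyclohexane-1,3-dione (alkene Z/E mixture), via Michael adduct 10 (not isolated), via cyclic keto ester 11 (not isolated), via keto acid 12 (not isolated)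
Conditions: NaOEt, EtOH, reflux; then 3 M aq. NaOH, reflux; then 2 M HCl to pH 2, 60 °C
Reagents that add atoms: none
Why: Michael addition of malonate to the enone, intramolecular Claisen (Dieckmann-type) condensation of the methyl ketone enolate onto an ester, saponification and decarboxylation build ring A as a 5-substituted cyclohexane-1,3-dione; the stereocentres of 10–12 are uncontrolled and vanish in the symmetric dione 13.

**Step 6**
Reactants: 13 5-{12-[4-(benzyloxy)-3,5-dimethoxyphenyl]dodec-11-en-1-yl}cyclohexane-1,3-dione
Product: 14 5-[12-(4-hydroxy-3,5-dimethoxyphenyl)dodecyl]cyclohexane-1,3-dione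
Conditions: H2 (1 atm), 10% Pd/C, EtOAc–EtOH, rt
Reagents that add atoms: none
Why: Heterogeneous catalytic hydrogenation should saturate the disubstituted alkene and hydrogenolyse the benzyl ether in one operation, while the enolised 1,3-dione and the methyl ethers are inert under neutral conditions.

**Step 7**
Reactants: 14 5-[12-(4-hydroxy-3,5-dimethoxyphenyl)dodecyl]cyclohexane-1,3-dione
Product: 15 3-chloro-5-[12-(4-hydroxy-3,5-dimethoxyphenyl)dodecyl]cyclohex-2-en-1-one (racemic)
Conditions: (COCl)2 (1.1 equiv), DMF (cat.), CH2Cl2, 0 °C; cold aq. NaHCO3 work-up; used crude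
Reagents that add atoms: oxalyl chloride, O=C(Cl)C(Cl)=O
Why: Vilsmeier-type conversion of the enolised dione (a vinylogous acid) into the β-chloroenone (a vinylogous acid chloride) should be far faster than acylation of the hindered 2,6-dimethoxyphenol without base, and any aryl formate or oxalate formed would be hydrolysed in the bicarbonate work-up; the new C5 stereocentre arises racemic and is erased in step 9.

**Step 8**
Reactants: 15 3-chloro-5-[12-(4-hydroxy-3,5-dimethoxyphenyl)dodecyl]cyclohex-2-en-1-one
Product: 17 macrocyclic enone: cyclohex-2-en-1-one whose C3 carries the oxygen of a 2,6-dimethoxyphenyl ring and whose C5 is tied by a (CH2)12 chain to C4 of that ring (20-membered ring; racemic), via cesium phenoxide 16 (not isolated)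
Conditions: Cs2CO3 (3 equiv), MeCN, 70 °C; 15 added by syringe pump over 12 h to about 2 mM final concentration
Reagents that add atoms: none
Why: Cs2CO3 forms the cesium phenoxide 16, whose oxygen adds to C3 (the β-carbon) of the chloroenone to give an enolate with a tetrahedral C3 that expels chloride, an addition–elimination (nucleophilic vinylic substitution) that yields the vinylogous aryl ester. The closest known reaction is the carbonate-mediated intermolecular coupling of phenols with 3-chlorocyclohex-2-enones to 3-aryloxycyclohex-2-enones, run here intramolecularly under the high-dilution regime used for macrocyclic SNAr etherifications. The 20-membered ring closes by 20-exo-trig attack (counted through C4) followed by elimination; no stereocentre is created and the racemic C5 centre is only carried along. Attack at oxygen instead of carbon is secured because both ortho positions of the phenoxide carry methoxy groups and the para position carries the chain, and attack at C3 instead of the carbonyl is secured because 1,2-addition is reversible and only conjugate addition can expel chloride. Ring closure over oligomerization is favoured by slow addition at high dilution, by the cesium counterion, and by the fact that the aryl vinylogous ester linkage can exchange with phenoxide, so that linear oligomers should re-equilibrate toward the unstrained monomeric ring. The step thus forms the di-ortho-substituted aryl ether bond without a metal and delivers ring A with its oxygen already meta to the ether carbon, one dehydrogenation away from the arene.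

**Step 9**
Reactants: 17 macrocyclic enone
Product: 20 macrocyclic diaryl ether with ring A as free phenol and ring B as its 2,6-dimethyl ether, via silyl dienol ether 18 (not isolated), via cross-conjugated dienone 19 (not isolated)
Conditions: LDA (1.1 equiv), THF, −78 °C; TMSCl; concentrate; then Pd(OAc)2 (1.1 equiv), MeCN, rt
Reagents that add atoms: none
Why: Kinetic deprotonation of the vinylogous ester at C6 (the α′ position, Stork–Danheiser regiochemistry) and O-silylation give the 2-silyloxy diene, which Saegusa–Ito oxidation with Pd(OAc)2 (divalent palladium) should convert by β-hydride elimination of the C5 hydrogen into the 2,5-dienone 19; this tautomerises to the phenol and removes the C5 stereocentre.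

**Step 10**
Reactants: 20 macrocyclic phenol dimethyl ether
Product: 21 CNP0314249.0 (target)
Conditions: BBr3 (5 equiv), CH2Cl2, −78 °C → rt; then MeOH, H2O
Reagents that add atoms: none
Why: Lewis-acid cleavage of the two aryl methyl ethers by BBr3 (SN2 attack of bromide on the O-methyl groups) should leave the diaryl ether and the alkyl chain untouched.

**Compound list**

1 | 12-bromododecan-1-ol | OCCCCCCCCCCCCBr | starting material
2 | triphenylphosphine | c1ccc(cc1)P(c1ccccc1)c1ccccc1 | starting material
3 | (12-hydroxydodecyl)triphenylphosphonium bromide | [Br-].OCCCCCCCCCCCC[P+](c1ccccc1)(c1ccccc1)c1ccccc1 | intermediate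
4 | 4-(benzyloxy)-3,5-dimethoxybenzaldehyde | COc1cc(C=O)cc(OC)c1OCc1ccccc1 | starting material
5 | 13-[4-(benzyloxy)-3,5-dimethoxyphenyl]tridec-12-en-1-ol (Z/E mixture, alkene geometry not specified) | OCCCCCCCCCCCC=Cc1cc(OC)c(OCc2ccccc2)c(OC)c1 | intermediate
6 | 13-[4-(benzyloxy)-3,5-dimethoxyphenyl]tridec-12-enal (Z/E mixture) | O=CCCCCCCCCCCC=Cc1cc(OC)c(OCc2ccccc2)c(OC)c1 | intermediate
7 | 1-(triphenyl-λ5-phosphanylidene)propan-2-one | CC(=O)C=P(c1ccccc1)(c1ccccc1)c1ccccc1 | starting material
8 | (3E)-16-[4-(benzyloxy)-3,5-dimethoxyphenyl]hexadeca-3,15-dien-2-one (15-alkene Z/E mixture) | CC(=O)/C=C/CCCCCCCCCCC=Cc1cc(OC)c(OCc2ccccc2)c(OC)c1 | intermediate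
9 | diethyl malonate | CCOC(=O)CC(=O)OCC | starting material
10 | diethyl 2-{16-[4-(benzyloxy)-3,5-dimethoxyphenyl]-2-oxohexadec-15-en-4-yl}propanedioate (racemic) | CCOC(=O)C(C(=O)OCC)C(CC(C)=O)CCCCCCCCCCC=Cc1cc(OC)c(OCc2ccccc2)c(OC)c1 | intermediate
11 | ethyl 6-{12-[4-(benzyloxy)-3,5-dimethoxyphenyl]dodec-11-en-1-yl}-2,4-dioxocyclohexane-1-carboxylate (racemic diastereomer mixture) | CCOC(=O)C1C(=O)CC(=O)CC1CCCCCCCCCCC=Cc1cc(OC)c(OCc2ccccc2)c(OC)c1 | intermediate
12 | 6-{12-[4-(benzyloxy)-3,5-dimethoxyphenyl]dodec-11-en-1-yl}-2,4-dioxocyclohexane-1-carboxylic acid (racemic diastereomer mixture) | OC(=O)C1C(=O)CC(=O)CC1CCCCCCCCCCC=Cc1cc(OC)c(OCc2ccccc2)c(OC)c1 | intermediate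
13 | 5-{12-[4-(benzyloxy)-3,5-dimethoxyphenyl]dodec-11-en-1-yl}cyclohexane-1,3-dione (alkene Z/E mixture) | O=C1CC(=O)CC(C1)CCCCCCCCCCC=Cc1cc(OC)c(OCc2ccccc2)c(OC)c1 | intermediate
14 | 5-[12-(4-hydroxy-3,5-dimethoxyphenyl)dodecyl]cyclohexane-1,3-dione | O=C1CC(=O)CC(C1)CCCCCCCCCCCCc1cc(OC)c(O)c(OC)c1 | intermediate
15 | 3-chloro-5-[12-(4-hydroxy-3,5-dimethoxyphenyl)dodecyl]cyclohex-2-en-1-one (racemic) | O=C1C=C(Cl)CC(C1)CCCCCCCCCCCCc1cc(OC)c(O)c(OC)c1 | intermediate
16 | cesium 4-[12-(3-chloro-5-oxocyclohex-3-en-1-yl)dodecyl]-2,6-dimethoxyphenolate (racemic) | [Cs+].[O-]c1c(OC)cc(CCCCCCCCCCCCC2CC(=O)C=C(Cl)C2)cc1OC | intermediate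
17 | macrocyclic enone: cyclohex-2-en-1-one whose C3 is bonded to the phenolic oxygen of a 2,6-dimethoxyphenyl ring and whose C5 is joined by a (CH2)12 chain to C4 of that ring (20-membered ring, racemic) | O=C1C=C2CC(C1)CCCCCCCCCCCCc1cc(OC)c(O2)c(OC)c1 | intermediate
18 | trimethylsilyl dienol ether of 17 (silyloxy on former C1, double bonds C1=C6 and C2=C3, racemic) | C[Si](C)(C)OC1=CC(CCCCCCCCCCCCc3cc(OC)c(O2)c(OC)c3)CC2=C1 | intermediate
19 | cross-conjugated dienone of the macrocycle (cyclohexa-2,5-dien-1-one with aryloxy on C3, chain on C5, CH2 at C4) | O=C1C=C2CC(=C1)CCCCCCCCCCCCc1cc(OC)c(O2)c(OC)c1 | intermediate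
20 | macrocyclic diaryl ether, ring A free phenol, ring B 2,6-dimethyl ether (the target with both ring B hydroxyls methylated) | Oc1cc2cc(c1)Oc1c(OC)cc(cc1OC)CCCCCCCCCCCC2 | intermediate
21 | CNP0314249.0: macrocyclic diaryl ether, 3-hydroxy-5-alkylphenyl (ring A) 2,6-dihydroxy-4-alkylphenyl (ring B) ether bridged by a (CH2)12 chain | Oc1cc2cc(c1)Oc1c(O)cc(cc1O)CCCCCCCCCCCC2 | target

**Step count and risks**

Total step count: 10. Longest linear sequence: 10 steps (from 1).

Steps most likely to fail:

Step 8. Intermolecular substitution may outrun the 20-membered closure and give oligomers, or the di-ortho-substituted phenoxide may add so slowly that the chloroenone decomposes. The fallback sets out from 13 and returns to the route at 21; it closes the same C–O bond at the aromatic oxidation level by palladium-catalysed etherification. Dione 13 is converted with HC(OMe)3 and catalytic TsOH in MeOH into the 3-methoxy enone F1. Saegusa–Ito aromatization as in step 9 (LDA, TMSCl; Pd(OAc)2, MeCN) gives the 5-alkenyl-3-methoxyphenol F2. Tf2O and pyridine in CH2Cl2 at 0 °C give the aryl triflate F3. H2 over Pd/C in EtOAc saturates the alkene and removes the benzyl group to give the phenol triflate F4. Buchwald–Hartwig-type diaryl ether formation (Pd(OAc)2, 2-di-tert-butylphosphino-2′,4′,6′-triisopropylbiphenyl, K3PO4, toluene, 100 °C, slow addition) closes the ring to the macrocyclic trimethyl ether F5. BBr3 as in step 10 then cleaves all three methyl ethers to 21.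

Step 7. The free phenol may be acylated by oxalyl chloride, ring B may be attacked by the chloroiminium salt, or phenol and chloroenone may condense with each other on concentration. The fallback sets out from 14 and returns at 17; it masks the phenol and unveils it only in the cyclization flask. TBSCl and imidazole in DMF, followed by a brief aqueous citric acid work-up that hydrolyses the silyl enol ether, give the aryl silyl ether dione F6. (COCl)2 with catalytic DMF gives the silyl-protected chloroenone F7. Slow addition of F7 to CsF in MeCN at 70 °C removes the silyl group, and the phenoxide, released at low stationary concentration, closes to 17.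

Step 9. The electron-rich silyloxy diene may be protodesilylated by the acetic acid released from Pd(OAc)2 and return 17, or β-hydride elimination of the C5 hydrogen may be slow in the bridged ring. The fallback sets out from 17 and returns at 20; it replaces the palladium step by a selenoxide syn-elimination. LDA in THF at −78 °C followed by PhSeBr gives the α′-phenylselanyl ketone F8, with selenium expected anti to the C5 chain and therefore syn to the C5 hydrogen. Oxidation with mCPBA in CH2Cl2 at −78 °C and warming with diisopropylamine eliminates benzeneselenenic acid toward C5, and the resulting dienone tautomerises to 20.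

**Further compounds**

F1 | step 8 | 5-{12-[4-(benzyloxy)-3,5-dimethoxyphenyl]dodec-11-en-1-yl}-3-methoxycyclohex-2-en-1-one (racemic, alkene Z/E mixture) | COC1=CC(=O)CC(C1)CCCCCCCCCCC=Cc1cc(OC)c(OCc2ccccc2)c(OC)c1
F2 | step 8 | 3-{12-[4-(benzyloxy)-3,5-dimethoxyphenyl]dodec-11-en-1-yl}-5-methoxyphenol (alkene Z/E mixture) | COc1cc(O)cc(c1)CCCCCCCCCCC=Cc1cc(OC)c(OCc2ccccc2)c(OC)c1
F3 | step 8 | 3-{12-[4-(benzyloxy)-3,5-dimethoxyphenyl]dodec-11-en-1-yl}-5-methoxyphenyl trifluoromethanesulfonate (alkene Z/E mixture) | COc1cc(OS(=O)(=O)C(F)(F)F)cc(c1)CCCCCCCCCCC=Cc1cc(OC)c(OCc2ccccc2)c(OC)c1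
F4 | step 8 | 3-[12-(4-hydroxy-3,5-dimethoxyphenyl)dodecyl]-5-methoxyphenyl trifluoromethanesulfonate | COc1cc(OS(=O)(=O)C(F)(F)F)cc(c1)CCCCCCCCCCCCc1cc(OC)c(O)c(OC)c1
F5 | step 8 | macrocyclic diaryl ether with all three hydroxyls as methyl ethers (tri-O-methyl target) | COc1cc2cc(c1)Oc1c(OC)cc(cc1OC)CCCCCCCCCCCC2
F6 | step 7 | 5-{12-[4-(tert-butyldimethylsilyloxy)-3,5-dimethoxyphenyl]dodecyl}cyclohexane-1,3-dione | O=C1CC(=O)CC(C1)CCCCCCCCCCCCc1cc(OC)c(O[Si](C)(C)C(C)(C)C)c(OC)c1
F7 | step 7 | 5-{12-[4-(tert-butyldimethylsilyloxy)-3,5-dimethoxyphenyl]dodecyl}-3-chlorocyclohex-2-en-1-one (racemic) | O=C1C=C(Cl)CC(C1)CCCCCCCCCCCCc1cc(OC)c(O[Si](C)(C)C(C)(C)C)c(OC)c1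
F8 | step 9 | 6-(phenylselanyl) derivative of macrocyclic enone 17, selenium on C6 trans to the chain on C5 (racemic, one enantiomer drawn) | O=C1C=C2C[C@@H](CCCCCCCCCCCCc3cc(OC)c(O2)c(OC)c3)[C@@H]1[Se]c1ccccc1
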